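The route rests on cutting both bonds that tie the nitrogen ring to the arene, C4–C4a and C1–C8a, in one stroke. It exploits that C4a and C8a are neighbours, with the C8 methoxy group beside C8a, so both can arise from an aryne on the preformed, symmetric biaryl. In the key step the lithium enolate of an N-silyl (S)-4-methylazetidin-2-one adds to C4a, the aryl anion at C8a attacks the lactam carbonyl and the benzocyclobutenoxide fragments. The aryne is thus inserted into the C(=O)–Cα bond and the four-membered lactam grows by two atoms into the six-membered nitrogen ring, with C3 already (S). Methyl addition at C1, cis-selective imine reduction and N-methylation finish the route.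

Key step: step 8

Remark on the chemistry: the SMILES fixes C1 (R) and C3 (S) but not the sense of the biaryl axis, so the axis is not controlled; if rotation about it is slow, the two rotamers of 23 would be separated by chromatography at the end.

Step 1
Reactants: 1 1-(3-methoxyphenyl)propan-2-one
Product: 2 1-(2-bromo-5-methoxyphenyl)propan-2-one
Conditions: NBS, MeCN, 0 °C → rt
Reagents that add atoms: N-bromosuccinimide, O=C1CCC(=O)N1Br
Why: Electrophilic aromatic bromination should go para to the methoxy group, the most activated and least hindered position, while the polar medium without acid or light leaves the ketone α-positions alone.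

Step 2
Reactants: 2 1-(2-bromo-5-methoxyphenyl)propan-2-one, 3 triethyl phosphonoacetate
Product: 5 4-(2-bromo-5-methoxyphenyl)-3-methylbut-2-enoic acid (E/Z mixture), via ethyl ester 4 (not isolated)
Conditions: 3, NaH, THF, 0 °C; then 2, 0 °C → rt; then NaOH, EtOH/H2O, reflux; HCl
Reagents that add atoms: sodium hydroxide, [Na+].[OH-]
Why: Horner–Wadsworth–Emmons olefination of the ketone followed by saponification should give the acid, and neither the E/Z ratio nor a shift of the double bond towards the arene matters because all isomers converge in step 3.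

Step 3
Reactants: 5 4-(2-bromo-5-methoxyphenyl)-3-methylbut-2-enoic acid (E/Z mixture)
Product: 6 5-bromo-8-methoxy-3-methylnaphthalen-1-yl acetate
Conditions: Ac2O, NaOAc, 140 °C
Reagents that add atoms: acetic anhydride, CC(=O)OC(C)=O
Why: The mixed anhydride should give a dienylketene that closes by 6π-electrocyclisation (the ring closure of Stobbe-type naphthol syntheses) onto the only free ortho position, the one beside OMe, since the other is blocked by Br, and the naphthol is acetylated in situ.

Step 4
Reactants: 6 5-bromo-8-methoxy-3-methylnaphthalen-1-yl acetate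
Product: 8 1-bromo-4,5-dimethoxy-7-methylnaphthalene, via naphthol 7 (not isolated)
Conditions: K2CO3, MeOH, rt; evaporate; then MeI, K2CO3, DMF, rt
Reagents that add atoms: methyl iodide, CI
Why: Methanolysis of the aryl acetate and Williamson O-methylation of the naphtholate should give the dimethyl ether.

Step 5
Reactants: 9 1-chloro-3,5-dimethoxybenzene, 8 1-bromo-4,5-dimethoxy-7-methylnaphthalene
Product: 12 1-(4-chloro-2,6-dimethoxyphenyl)-4,5-dimethoxy-7-methylnaphthalene, via aryllithium 10 (not isolated), via arylzinc chloride 11 (not isolated)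
Conditions: 9 (1.3 equiv), n-BuLi (1.2 equiv), THF, 0 °C; ZnCl2, 0 °C → rt; then 8, Pd(PPh3)4 (5 mol %), 65 °C
Reagents that add atoms: none
Why: Directed ortho-metalation between the two methoxy groups, transmetalation to zinc and Negishi coupling should join the rings, because Pd(PPh3)4 inserts into the C–Br bond but not into the unactivated C–Cl bond; the new axis is not stereogenic since the phenyl ring is symmetric.

Step 6
Reactants: 13 (S)-3-aminobutanoic acid
Product: 14 (S)-4-methylazetidin-2-one
Conditions: PPh3, 2,2'-dipyridyl disulfide, MeCN (high dilution), 80 °C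
Reagents that add atoms: none
Why: Dehydrative β-lactam closure of the β-amino acid through its 2-pyridyl thioester (redox condensation) should not touch the stereocentre, which comes from the chiral pool.

Step 7
Reactants: 14 (S)-4-methylazetidin-2-one
Product: 15 (S)-1-(tert-butyldimethylsilyl)-4-methylazetidin-2-one
Conditions: TBSCl, Et3N, DMAP (cat.), CH2Cl2, 0 °C → rt
Reagents that add atoms: tert-butyldimethylsilyl chloride, CC(C)(C)[Si](C)(C)Cl
Why: N-silylation of the lactam blocks N-arylation and allows clean enolisation at C3 in the next step.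

Step 8
Reactants: 15 (S)-1-(tert-butyldimethylsilyl)-4-methylazetidin-2-one, 12 1-(4-chloro-2,6-dimethoxyphenyl)-4,5-dimethoxy-7-methylnaphthalene
Product: 19 (S)-7-(4,5-dimethoxy-7-methylnaphthalen-1-yl)-6,8-dimethoxy-3-methyl-3,4-dihydroisoquinolin-1(2H)-one, via lithium enolate 16 (not isolated), via aryne 17 (not isolated), via N-silyl lactam 18 (not isolated)
Conditions: 15 (2.5 equiv), LDA (2.5 equiv), THF, −78 °C; then 12 (1 equiv), LiTMP (1.5 equiv), −78 → −20 °C; then 1 M HCl, THF, rt
Reagents that add atoms: none
Why: Proposed new method: LiTMP should remove one of the two equivalent protons of 12 between Cl and OMe and loss of LiCl gives aryne 17, to which the α-carbon of enolate 16 adds at the carbon remote from the flanking methoxy group (future C4a), because the charge then develops on the carbon next to oxygen (future C8a), where the inductive effect of OMe and O–Li chelation stabilise it. This aryllithium closes on the strained, ketone-like lactam carbonyl in a 4-exo-trig mode to a benzocyclobutenoxide fused to the azetidine, and the strain of two fused four-membered rings drives heterolysis of the old C2–C3 lactam bond, so the six-membered ring arises by fragmentation (not by a ring closure of its own) and the C4 benzylic anion is protonated by the amine present. The net change is insertion of the aryne into the C(=O)–Cα bond, a two-atom ring expansion of the azetidinone to the N-silyl dihydroisoquinolinone 18, which the acidic work-up desilylates to 19. The closest known reaction types are the tandem addition–rearrangement of α-lithionitriles with 3-methoxyarynes, the ring expansion of cyclic ketone enolates with arynes through benzocyclobutenoxides and the acyl-alkylation of arynes with cyclic β-keto esters; a β-lactam enolate has not been shown to react this way. No stereocentre is formed: C3 is C4 of 15, which is neither deprotonated nor part of a broken bond, and C4 ends as CH2. The step needs C-arylation rather than N- or O-arylation (N is blocked by silicon and lithium enolates arylate at carbon) and acyl capture of the aryl anion faster than its protonation, which the proximity and electrophilicity of the β-lactam carbonyl should secure.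

Step 9
Reactants: 19 (S)-7-(4,5-dimethoxy-7-methylnaphthalen-1-yl)-6,8-dimethoxy-3-methyl-3,4-dihydroisoquinolin-1(2H)-one
Product: 22 (1R,3S)-7-(4,5-dimethoxy-7-methylnaphthalen-1-yl)-6,8-dimethoxy-1,3-dimethyl-1,2,3,4-tetrahydroisoquinoline, via N-trimethylsilyl lactam 20 (not isolated), via cyclic imine 21 (not isolated)
Conditions: TMSCl, Et3N, toluene, 60 °C; filter under argon; MeLi, Et2O, −20 °C → rt; then MeOH, NaBH4, −20 °C → rt
Reagents that add atoms: methyllithium, [Li]C
Why: Addition of MeLi to the N-silyl lactam and loss of lithium trimethylsilanolate (aza-Peterson-type synthesis of cyclic ketimines) should give imine 21, and NaBH4 should deliver hydride to C1 of the half-chair with the C3 methyl group pseudo-equatorial so that both methyl groups end pseudo-equatorial, which sets C1 as R (1,3-cis), the known course for 1,3-dimethyl-3,4-dihydroisoquinolines that carry no substituent on nitrogen.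

Step 10
Reactants: 22 (1R,3S)-7-(4,5-dimethoxy-7-methylnaphthalen-1-yl)-6,8-dimethoxy-1,3-dimethyl-1,2,3,4-tetrahydroisoquinoline
Product: 23 ancistrobrevine A
Conditions: 37% aq HCHO, NaBH(OAc)3, ClCH2CH2Cl, rt
Reagents that add atoms: formaldehyde, C=O
Why: Reductive amination of the secondary amine through its iminium ion should install the N-methyl group without touching C1 or C3; methylation is placed after the reduction because N-alkyl iminium salts of this type reduce with 1,3-trans selectivity.

Compound list
1 | 1-(3-methoxyphenyl)propan-2-one | COc1cccc(CC(C)=O)c1 | starting material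
2 | 1-(2-bromo-5-methoxyphenyl)propan-2-one | COc1ccc(Br)c(CC(C)=O)c1 | intermediate
3 | triethyl phosphonoacetate | CCOC(=O)CP(=O)(OCC)OCC | starting material
4 | ethyl 4-(2-bromo-5-methoxyphenyl)-3-methylbut-2-enoate (E/Z mixture) | COc1ccc(Br)c(CC(C)=CC(=O)OCC)c1 | intermediate
5 | 4-(2-bromo-5-methoxyphenyl)-3-methylbut-2-enoic acid (E/Z mixture) | COc1ccc(Br)c(CC(C)=CC(=O)O)c1 | intermediate
6 | 5-bromo-8-methoxy-3-methylnaphthalen-1-yl acetate | CC(=O)Oc1cc(C)cc2c(Br)ccc(OC)c12 | intermediate
7 | 5-bromo-8-methoxy-3-methylnaphthalen-1-ol | COc1ccc(Br)c2cc(C)cc(O)c12 | intermediate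
8 | 1-bromo-4,5-dimethoxy-7-methylnaphthalene | COc1ccc(Br)c2cc(C)cc(OC)c12 | intermediate
9 | 1-chloro-3,5-dimethoxybenzene | COc1cc(Cl)cc(OC)c1 | starting material
10 | (4-chloro-2,6-dimethoxyphenyl)lithium | [Li]c1c(OC)cc(Cl)cc1OC | intermediate
11 | (4-chloro-2,6-dimethoxyphenyl)zinc chloride | Cl[Zn]c1c(OC)cc(Cl)cc1OC | intermediate
12 | 1-(4-chloro-2,6-dimethoxyphenyl)-4,5-dimethoxy-7-methylnaphthalene | COc1cc(Cl)cc(OC)c1-c1ccc(OC)c2c(OC)cc(C)cc12 | intermediate
13 | (S)-3-aminobutanoic acid | C[C@H](N)CC(=O)O | starting material
14 | (S)-4-methylazetidin-2-one | C[C@H]1CC(=O)N1 | intermediate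
15 | (S)-1-(tert-butyldimethylsilyl)-4-methylazetidin-2-one | C[C@H]1CC(=O)N1[Si](C)(C)C(C)(C)C | intermediate
16 | lithium enolate of 15 (O-lithio, C2=C3 double bond, 4S) | C[C@H]1C=C(O[Li])N1[Si](C)(C)C(C)(C)C | intermediate
17 | 4-(4,5-dimethoxy-7-methylnaphthalen-1-yl)-3,5-dimethoxybenzyne (triple bond C1≡C2, OMe on C3 and C5) | COC1=C(c2ccc(OC)c3c(OC)cc(C)cc23)C(OC)=CC#C1 | intermediate
18 | (S)-2-(tert-butyldimethylsilyl)-7-(4,5-dimethoxy-7-methylnaphthalen-1-yl)-6,8-dimethoxy-3-methyl-3,4-dihydroisoquinolin-1(2H)-one | COc1cc2c(c(OC)c1-c1ccc(OC)c3c(OC)cc(C)cc13)C(=O)N([Si](C)(C)C(C)(C)C)[C@@H](C)C2 | intermediate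
19 | (S)-7-(4,5-dimethoxy-7-methylnaphthalen-1-yl)-6,8-dimethoxy-3-methyl-3,4-dihydroisoquinolin-1(2H)-one | COc1cc2c(c(OC)c1-c1ccc(OC)c3c(OC)cc(C)cc13)C(=O)N[C@@H](C)C2 | intermediate
20 | (S)-7-(4,5-dimethoxy-7-methylnaphthalen-1-yl)-6,8-dimethoxy-3-methyl-2-(trimethylsilyl)-3,4-dihydroisoquinolin-1(2H)-one | COc1cc2c(c(OC)c1-c1ccc(OC)c3c(OC)cc(C)cc13)C(=O)N([Si](C)(C)C)[C@@H](C)C2 | intermediate
21 | (S)-7-(4,5-dimethoxy-7-methylnaphthalen-1-yl)-6,8-dimethoxy-1,3-dimethyl-3,4-dihydroisoquinoline | COc1cc2c(c(OC)c1-c1ccc(OC)c3c(OC)cc(C)cc13)C(C)=N[C@@H](C)C2 | intermediate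
22 | (1R,3S)-7-(4,5-dimethoxy-7-methylnaphthalen-1-yl)-6,8-dimethoxy-1,3-dimethyl-1,2,3,4-tetrahydroisoquinoline (1,3-cis) | COc1cc2c(c(OC)c1-c1ccc(OC)c3c(OC)cc(C)cc13)[C@@H](C)N[C@@H](C)C2 | intermediate
23 | ancistrobrevine A, (1R,3S)-7-(4,5-dimethoxy-7-methylnaphthalen-1-yl)-6,8-dimethoxy-1,2,3-trimethyl-1,2,3,4-tetrahydroisoquinoline | COc1cc2c(c(OC)c1-c1ccc(OC)c3c(OC)cc(C)cc13)[C@@H](C)N(C)[C@@H](C)C2 | target

Total step count: 10. Longest linear sequence: 8 steps (steps 1–5, then 8–10).

Steps most likely to fail

Step 8 (proposed new method). What may go wrong: protonation of the aryl anion by the amine before it closes on the lactam carbonyl, collapse of the tetrahedral intermediate by C–N instead of C–C cleavage, or ring opening of the C4 benzylic anion by β-elimination of the amide nitrogen. The fallback uses known chemistry, sets out from 12 and comes back at 22; it closes the nitrogen ring by condensation instead of growing it from the four-membered ring. Aryne 17 is generated from 12 as before (LiTMP, THF, −78 → −20 °C) in the presence of the N,C-dilithio derivative (LDA, 2 equiv) of commercial (S)-3-(tert-butoxycarbonylamino)butanenitrile, C[C@H](NC(=O)OC(C)(C)C)CC#N. The tandem addition–rearrangement known for α-lithionitriles and 3-methoxyarynes should place the side chain on C4a and the nitrile on C8a to give tert-butyl N-[(2S)-1-[2-cyano-4-(4,5-dimethoxy-7-methylnaphthalen-1-yl)-3,5-dimethoxyphenyl]propan-2-yl]carbamate F1. Addition of MeLi to the nitrile and hydrolysis of the ketimine with aqueous acid should give the methyl ketone tert-butyl N-[(2S)-1-[2-acetyl-4-(4,5-dimethoxy-7-methylnaphthalen-1-yl)-3,5-dimethoxyphenyl]propan-2-yl]carbamate F2. TFA in CH2Cl2 removes the Boc group, the amino ketone closes to imine 21, and NaBH4 in MeOH gives 22.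

Step 9. What may go wrong: attack of MeLi at silicon (desilylation back to the lactam anion) or slow addition to the carbonyl shielded by the C8 methoxy group, so that no imine forms. The fallback sets out from 19 and comes back at 22, with electrophilic activation in place of nucleophilic addition. Tf2O and 2-fluoropyridine in CH2Cl2 (−78 → 0 °C) should convert the secondary lactam into the cyclic imidoyl triflate (S)-7-(4,5-dimethoxy-7-methylnaphthalen-1-yl)-6,8-dimethoxy-3-methyl-3,4-dihydroisoquinolin-1-yl trifluoromethanesulfonate F3. MeMgBr with CeCl3 (−78 °C → rt) displaces the triflate to give imine 21, and NaBH4 in MeOH gives 22.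

Step 5. What may go wrong: slow transmetalation and reductive elimination at the arylzinc flanked by two methoxy groups, so that homocoupling of the bromide and protonation of the zinc reagent take over. The fallback sets out from 8 and 9 and comes back at 12, with the polarity of the partners reversed. Miyaura borylation of 8 (B2pin2, PdCl2(dppf), KOAc, dioxane, 90 °C) should give 2-(4,5-dimethoxy-7-methylnaphthalen-1-yl)-4,4,5,5-tetramethyl-1,3,2-dioxaborolane F4. Aryllithium 10, made from 9 as in step 5, is quenched with I2 to give 5-chloro-2-iodo-1,3-dimethoxybenzene F5. Suzuki–Miyaura coupling of F4 with F5 at the C–I bond (Pd(PPh3)4, K3PO4, DME/H2O, 85 °C) should give 12.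

Further compounds
F1 | step 8 | tert-butyl N-[(2S)-1-[2-cyano-4-(4,5-dimethoxy-7-methylnaphthalen-1-yl)-3,5-dimethoxyphenyl]propan-2-yl]carbamate | COc1cc(C[C@H](C)NC(=O)OC(C)(C)C)c(C#N)c(OC)c1-c1ccc(OC)c2c(OC)cc(C)cc12
F2 | step 8 | tert-butyl N-[(2S)-1-[2-acetyl-4-(4,5-dimethoxy-7-methylnaphthalen-1-yl)-3,5-dimethoxyphenyl]propan-2-yl]carbamate | COc1cc(C[C@H](C)NC(=O)OC(C)(C)C)c(C(C)=O)c(OC)c1-c1ccc(OC)c2c(OC)cc(C)cc12
F3 | step 9 | (S)-7-(4,5-dimethoxy-7-methylnaphthalen-1-yl)-6,8-dimethoxy-3-methyl-3,4-dihydroisoquinolin-1-yl trifluoromethanesulfonate | COc1cc2c(c(OC)c1-c1ccc(OC)c3c(OC)cc(C)cc13)C(OS(=O)(=O)C(F)(F)F)=N[C@@H](C)C2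
F4 | step 5 | 2-(4,5-dimethoxy-7-methylnaphthalen-1-yl)-4,4,5,5-tetramethyl-1,3,2-dioxaborolane | COc1ccc(B2OC(C)(C)C(C)(C)O2)c2cc(C)cc(OC)c12
F5 | step 5 | 5-chloro-2-iodo-1,3-dimethoxybenzene | COc1cc(Cl)cc(OC)c1I
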